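**Plan**

- Feature and main cut: in the γ-lactone ring, O1–C2(=O)–C3 with the vanillyl CH2 is a latent ketene. C4–C5 with the isovanillyl CH2 is the C=C of a 1-alkenyl sulfoxide. C3–C4 and C5–O1 are therefore cut together.
- Further cuts: S–C(sp) of an alkynyl sulfoxide and ArCH2–C(sp) on the isovanillyl arm, and ArCH2–CCl2 on the vanillyl arm.
- Forward order: two four-step arms from the O-benzylated benzylic alcohols converge in step 9. That step makes the only ring to be built (the lactone) and both skeletal bonds in one operation.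
- Stereochemistry: the sulfur centre comes from (+)-menthyl (R)-p-toluenesulfinate and is relayed to C4 through the [3,3] shift. C3 is set afterwards by equilibration to the trans lactone against the fixed C4.
- End game: tin hydride removes Cl (C3) and S-aryl (C5), base epimerises C3, and hydrogenolysis frees the two phenols.

Key step: step 9

Assumption: the sense of sulfur-to-carbon transfer is taken from the chair model (p-tolyl equatorial, lone pair axial); if practice showed the opposite sense, the equally available (−)-menthyl (S)-p-toluenesulfinate would be used with no other change.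

All five starting materials are catalogue compounds.

**Step 1**
Reactants: 1 3-benzyloxy-4-methoxybenzyl alcohol
Product: 2 3-benzyloxy-4-methoxybenzyl bromide
Conditions: PBr3 (0.4 equiv), Et2O, 0 °C; used without storage
Reagents that add atoms: phosphorus tribromide, BrP(Br)Br
Why: Bromodehydroxylation of an electron-rich benzylic alcohol (SN2 on the phosphite ester) is fast at 0 °C and leaves both aryl ethers untouched.

**Step 2**
Reactants: 2 3-benzyloxy-4-methoxybenzyl bromide; 3 ethynylmagnesium bromide (THF solution)
Product: 4 2-benzyloxy-1-methoxy-4-(prop-2-yn-1-yl)benzene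
Conditions: 3 (2.5 equiv), CuBr (10 mol %), THF, 50 °C; then H2O
Reagents that add atoms: none
Why: Copper-catalysed sp3–sp cross-coupling of a benzylic bromide with an alkynyl Grignard reagent, in which the excess of 3 suppresses double benzylation and the moderate temperature limits propargyl-to-allene isomerisation.

**Step 3**
Reactants: 4 2-benzyloxy-1-methoxy-4-(prop-2-yn-1-yl)benzene; 5 (1S,2R,5S)-(+)-menthyl (R)-p-toluenesulfinate
Product: 7 (R)-3-(3-benzyloxy-4-methoxyphenyl)prop-1-ynyl p-tolyl sulfoxide, via alkynylmagnesium bromide 6 (not isolated)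
Conditions: EtMgBr (1.0 equiv), THF, 0 °C → rt; solution added to 5 (1.1 equiv) in toluene, −20 → 0 °C; then H2O
Reagents that add atoms: none
Why: Andersen sulfoxide synthesis, in which the alkynyl Grignard reagent displaces mentholate from sulfur with clean inversion so that the (R)-sulfinate fixes the sulfur stereocentre of 7, while inverse addition in toluene keeps excess base away from the acidic propargylic CH2.

**Step 4**
Reactants: 7 (R)-3-(3-benzyloxy-4-methoxyphenyl)prop-1-ynyl p-tolyl sulfoxide
Product: 9 (S)-(E)-3-(3-benzyloxy-4-methoxyphenyl)prop-1-enyl p-tolyl sulfoxide, via alpha-aluminated vinyl sulfoxide 8 (not isolated)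
Conditions: iBu2AlH (1.2 equiv), THF, −78 °C; then aq. potassium sodium tartrate
Reagents that add atoms: none
Why: Conjugate hydride reduction (net anti hydroalumination, then protonolysis) of a 1-alkynyl sulfoxide is an established route to (E)-1-alkenyl sulfoxides and leaves sulfur untouched, the descriptor changing from R to S only because alkynyl outranks p-tolyl whereas vinyl does not.

**Step 5**
Reactants: 10 4-benzyloxy-3-methoxybenzyl alcohol
Product: 11 4-benzyloxy-3-methoxybenzyl bromide
Conditions: PBr3 (0.4 equiv), Et2O, 0 °C; used without storage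
Reagents that add atoms: phosphorus tribromide, BrP(Br)Br
Why: Bromodehydroxylation as in step 1, giving a benzylic bromide that is a standard electrophile of lignan lactone chemistry.

**Step 6**
Reactants: 12 methyl dichloroacetate; 11 4-benzyloxy-3-methoxybenzyl bromide
Product: 14 methyl 3-(4-benzyloxy-3-methoxyphenyl)-2,2-dichloropropanoate, via lithium dichloroenolate 13 (not isolated)
Conditions: LiN(iPr)2 (1.05 equiv), THF, −78 °C; then 11, DMPU, −78 → −40 °C
Reagents that add atoms: none
Why: Ester enolate alkylation, in which the lithium enolate of a dichloroacetate persists at −78 °C and is intercepted by the highly SN2-active benzylic bromide with DMPU as cosolvent; no stereocentre is formed.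

**Step 7**
Reactants: 14 methyl 3-(4-benzyloxy-3-methoxyphenyl)-2,2-dichloropropanoate
Product: 16 3-(4-benzyloxy-3-methoxyphenyl)-2,2-dichloropropanoic acid, via lithium carboxylate 15 (not isolated)
Conditions: LiOH (1.2 equiv), THF–H2O, 0 °C; then 1 M HCl
Reagents that add atoms: lithium hydroxide, [Li+].[OH-]
Why: Saponification, in which the two α-chlorines activate the ester so that hydroxide attacks the carbonyl at 0 °C faster than it can eliminate HCl towards the α-chlorocinnamate.

**Step 8**
Reactants: 16 3-(4-benzyloxy-3-methoxyphenyl)-2,2-dichloropropanoic acid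
Product: 17 3-(4-benzyloxy-3-methoxyphenyl)-2,2-dichloropropanoyl chloride
Conditions: (COCl)2 (1.5 equiv), DMF (cat.), CH2Cl2, 0 °C → rt; volatiles removed, toluene chase
Reagents that add atoms: oxalyl chloride, O=C(Cl)C(=O)Cl
Why: Acid chloride formation through the Vilsmeier-type chloroiminium catalyst is mild enough for the benzyl ether and the gem-dichloride, and complete removal of oxalyl chloride protects the sulfoxide of the next step.

**Step 9**
Reactants: 9 (S)-(E)-3-(3-benzyloxy-4-methoxyphenyl)prop-1-enyl p-tolyl sulfoxide; 17 3-(4-benzyloxy-3-methoxyphenyl)-2,2-dichloropropanoyl chloride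
Product: 21 (3S,4S,5S)-4-(3-benzyloxy-4-methoxybenzyl)-3-(4-benzyloxy-3-methoxybenzyl)-3-chloro-5-(p-tolylsulfanyl)dihydrofuran-2(3H)-one, via chloroketene 18 (not isolated), via oxysulfonium enolate 19 (not isolated), via thionium carboxylate 20 (not isolated)
Conditions: Zn–Cu couple (10 equiv), 9 (1 equiv), Et2O, 35 °C; 17 (3 equiv) in Et2O added over 4 h by syringe pump
Reagents that add atoms: none
Why: Proposed new method: Zn strips two chlorines from 17 to give the alkyl(chloro)ketene 18, the sulfinyl oxygen of 9 adds to its central carbon from the side of the small chlorine to give the (Z)-enolate 19, a charge-accelerated chair-like [3,3] shift breaks S–O and makes C3–C4, and the carboxylate of 20 then captures the thionium carbon to make C5–O1. The closest known reaction type is the lactonisation of enantiopure 1-alkenyl sulfoxides, 3-arylprop-1-enyl ones included, with dichloroketene made from trichloroacetyl chloride and Zn–Cu couple; what is new is that one ketene chlorine is replaced by a benzylic carbon. The single ring formed, the γ-lactone, closes 5-exo-trig by oxygen attack on the C5=S+ carbon (Pummerer-type capture). C4 is controlled by the sulfur stereocentre acting through the E alkene: with p-tolyl equatorial and the lone pair axial on the chair, (S)-sulfur lets C3 reach only the alkene face that leads to the (4R) centre of the target (written 4S in 21 only because the chlorine lifts C3 above C5 in the ranking). C3 follows from the (Z)-enolate geometry in the same chair (the two benzyl groups trans) and C5 from return of the carboxylate to the face from which oxygen left sulfur (net syn addition, 4,5-trans), but both centres are erased or equilibrated later, so only the transfer to C4 is required. The step needs O-acylation of the sulfoxide to outrun ketene dimerisation, [2+2] addition and direct attack of 17 on the sulfoxide, which is served by the retained chlorine and the ZnCl2 formed in situ (both keep 18 electrophilic) and by slow addition of 17, while the base-free medium keeps the alkene from moving into conjugation with the arene and so shuts off racemisation through an allyl sulfoxide.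

**Step 10**
Reactants: 21 (3S,4S,5S)-4-(3-benzyloxy-4-methoxybenzyl)-3-(4-benzyloxy-3-methoxybenzyl)-3-chloro-5-(p-tolylsulfanyl)dihydrofuran-2(3H)-one
Product: 23 (3S,4R)-4-(3-benzyloxy-4-methoxybenzyl)-3-(4-benzyloxy-3-methoxybenzyl)dihydrofuran-2(3H)-one, via dechlorinated thio lactone 22 (not isolated)
Conditions: Bu3SnH (3 equiv), AIBN (0.2 equiv), toluene, 100 °C
Reagents that add atoms: none
Why: Radical chain reduction, the reaction type used to strip ketene-derived chloro thio lactones, should take the tertiary α-carbonyl chlorine first and then the sulfur of the O,S-acetal; hydrogen transfer to the planar C3 radical anti to the C4 benzyl should favour the cis epimer drawn, which does not matter because the C3 epimer mixture is equilibrated next and C4 is not touched.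

**Step 11**
Reactants: 23 (3S,4R)-4-(3-benzyloxy-4-methoxybenzyl)-3-(4-benzyloxy-3-methoxybenzyl)dihydrofuran-2(3H)-one
Product: 24 (3R,4R)-4-(3-benzyloxy-4-methoxybenzyl)-3-(4-benzyloxy-3-methoxybenzyl)dihydrofuran-2(3H)-one
Conditions: DBU (1 equiv), toluene, 80 °C
Reagents that add atoms: none
Why: Base-mediated epimerisation through the lactone enolate affects only the acidic C3, and the thermodynamic preference of α,β-dibenzylbutyrolactones for the trans arrangement sets (3R) relative to the fixed (4R) centre.

**Step 12**
Reactants: 24 (3R,4R)-4-(3-benzyloxy-4-methoxybenzyl)-3-(4-benzyloxy-3-methoxybenzyl)dihydrofuran-2(3H)-one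
Product: 25 (3R,4R)-3-(4-hydroxy-3-methoxybenzyl)-4-(3-hydroxy-4-methoxybenzyl)dihydrofuran-2(3H)-one
Conditions: H2 (1 atm), 10% Pd/C, EtOAc–EtOH, rt
Reagents that add atoms: none
Why: Catalytic hydrogenolysis cleaves the two benzyl aryl ethers under neutral conditions that leave the lactone, the methyl ethers and both stereocentres unchanged, sulfur and tin having been removed two purifications earlier.

**Compound list**

1 | 3-benzyloxy-4-methoxybenzyl alcohol | COc1ccc(CO)cc1OCc1ccccc1 | starting material
2 | 3-benzyloxy-4-methoxybenzyl bromide | COc1ccc(CBr)cc1OCc1ccccc1 | intermediate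
3 | ethynylmagnesium bromide | C#C[Mg]Br | starting material
4 | 2-benzyloxy-1-methoxy-4-(prop-2-yn-1-yl)benzene | C#CCc1ccc(OC)c(OCc2ccccc2)c1 | intermediate
5 | (1S,2R,5S)-(+)-menthyl (R)-p-toluenesulfinate | CC(C)[C@H]1CC[C@H](C)C[C@@H]1O[S@@](=O)c1ccc(C)cc1 | starting material
6 | [3-(3-benzyloxy-4-methoxyphenyl)prop-1-ynyl]magnesium bromide | Br[Mg]C#CCc1ccc(OC)c(OCc2ccccc2)c1 | intermediate
7 | (R)-3-(3-benzyloxy-4-methoxyphenyl)prop-1-ynyl p-tolyl sulfoxide | Cc1ccc([S@@](=O)C#CCc2ccc(OC)c(OCc3ccccc3)c2)cc1 | intermediate
8 | (E)-[3-(3-benzyloxy-4-methoxyphenyl)-1-(p-tolylsulfinyl)prop-1-enyl]diisobutylalane, sulfur arranged as in 7 | Cc1ccc([S@@](=O)/C([Al](CC(C)C)CC(C)C)=C/Cc2ccc(OC)c(OCc3ccccc3)c2)cc1 | intermediate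
9 | (S)-(E)-3-(3-benzyloxy-4-methoxyphenyl)prop-1-enyl p-tolyl sulfoxide | Cc1ccc([S@@](=O)/C=C/Cc2ccc(OC)c(OCc3ccccc3)c2)cc1 | intermediate
10 | 4-benzyloxy-3-methoxybenzyl alcohol | COc1cc(CO)ccc1OCc1ccccc1 | starting material
11 | 4-benzyloxy-3-methoxybenzyl bromide | COc1cc(CBr)ccc1OCc1ccccc1 | intermediate
12 | methyl dichloroacetate | COC(=O)C(Cl)Cl | starting material
13 | lithium enolate of methyl dichloroacetate | COC([O-])=C(Cl)Cl.[Li+] | intermediate
14 | methyl 3-(4-benzyloxy-3-methoxyphenyl)-2,2-dichloropropanoate | COC(=O)C(Cl)(Cl)Cc1ccc(OCc2ccccc2)c(OC)c1 | intermediate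
15 | lithium 3-(4-benzyloxy-3-methoxyphenyl)-2,2-dichloropropanoate | [Li+].[O-]C(=O)C(Cl)(Cl)Cc1ccc(OCc2ccccc2)c(OC)c1 | intermediate
16 | 3-(4-benzyloxy-3-methoxyphenyl)-2,2-dichloropropanoic acid | OC(=O)C(Cl)(Cl)Cc1ccc(OCc2ccccc2)c(OC)c1 | intermediate
17 | 3-(4-benzyloxy-3-methoxyphenyl)-2,2-dichloropropanoyl chloride | O=C(Cl)C(Cl)(Cl)Cc1ccc(OCc2ccccc2)c(OC)c1 | intermediate
18 | (4-benzyloxy-3-methoxybenzyl)chloroketene | O=C=C(Cl)Cc1ccc(OCc2ccccc2)c(OC)c1 | intermediate
19 | (S)-configured (E)-alkenyl(p-tolyl)oxysulfonium (Z)-enolate zwitterion, O–S cis to Cl | Cc1ccc([S@@+](O/C([O-])=C(\Cl)Cc2ccc(OCc3ccccc3)c(OC)c2)/C=C/Cc2ccc(OC)c(OCc3ccccc3)c2)cc1 | intermediate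
20 | open-chain p-tolylthionium carboxylate zwitterion with the C3 and C4 configurations of 21 | COc1ccc(C[C@@H](C=[S+]c2ccc(C)cc2)[C@@](Cl)(Cc2ccc(OCc3ccccc3)c(OC)c2)C(=O)[O-])cc1OCc1ccccc1 | intermediate
21 | (3S,4S,5S)-4-(3-benzyloxy-4-methoxybenzyl)-3-(4-benzyloxy-3-methoxybenzyl)-3-chloro-5-(p-tolylsulfanyl)dihydrofuran-2(3H)-one | COc1ccc(C[C@H]2[C@H](Sc3ccc(C)cc3)OC(=O)[C@]2(Cl)Cc2ccc(OCc3ccccc3)c(OC)c2)cc1OCc1ccccc1 | intermediate
22 | (3S,4R,5S)-4-(3-benzyloxy-4-methoxybenzyl)-3-(4-benzyloxy-3-methoxybenzyl)-5-(p-tolylsulfanyl)dihydrofuran-2(3H)-one (C3 drawn as the expected epimer) | COc1ccc(C[C@H]2[C@H](Sc3ccc(C)cc3)OC(=O)[C@H]2Cc2ccc(OCc3ccccc3)c(OC)c2)cc1OCc1ccccc1 | intermediate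
23 | (3S,4R)-4-(3-benzyloxy-4-methoxybenzyl)-3-(4-benzyloxy-3-methoxybenzyl)dihydrofuran-2(3H)-one (cis; C3 drawn as the expected epimer) | COc1ccc(C[C@H]2COC(=O)[C@H]2Cc2ccc(OCc3ccccc3)c(OC)c2)cc1OCc1ccccc1 | intermediate
24 | (3R,4R)-4-(3-benzyloxy-4-methoxybenzyl)-3-(4-benzyloxy-3-methoxybenzyl)dihydrofuran-2(3H)-one (trans) | COc1ccc(C[C@H]2COC(=O)[C@@H]2Cc2ccc(OCc3ccccc3)c(OC)c2)cc1OCc1ccccc1 | intermediate
25 | (3R,4R)-3-(4-hydroxy-3-methoxybenzyl)-4-(3-hydroxy-4-methoxybenzyl)dihydrofuran-2(3H)-one (CNP0309867.1) | COc1ccc(C[C@H]2COC(=O)[C@@H]2Cc2ccc(O)c(OC)c2)cc1O | target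

**Step count**

Total step count: 12.
Longest linear sequence: 8 steps (steps 1–4 or steps 5–8, then steps 9–12).

**Steps most likely to fail**

**Step 9.** Several processes could outrun O-acylation of the sulfoxide.
- The alkyl(chloro)ketene is less electrophilic than dichloroketene and may dimerise.
- The acid chloride may attack the sulfoxide directly (deoxygenation, additive Pummerer reaction).
- The chair may lose facial fidelity.

The fallback uses only known chemistry and sets out from 9. Trichloroacetyl chloride and Zn–Cu couple generate dichloroketene F1, which lactonises 9 to the 3,3-dichloro-5-(p-tolylsulfanyl) lactone F2 with the same sulfur-to-C4 transfer. Bu3SnH with AIBN removes both chlorines and the sulfur group to give the (R)-β-benzyl lactone F3. LiN(SiMe3)2 in THF at −78 °C converts F3 into its lithium enolate F4. Bromide 11 alkylates F4 anti to the C4 substituent, and the route is rejoined at 24. The C3–CH2 bond is then made by enolate alkylation instead of being carried in by the ketene.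

**Step 3.** The mentholate that is released, or unreacted Grignard reagent, may deprotonate the doubly activated propargylic CH2. This would drive propargyl-to-allenyl isomerisation of the alkynyl sulfoxide.

The fallback sets out from 4. Hydrozirconation with Cp2Zr(H)Cl gives the (E)-alkenylzirconocene chloride F5. Iodinolysis with I2 gives the (E)-vinyl iodide F6. Iodine–lithium exchange with t-BuLi (2 equiv) in Et2O at −78 °C gives the (E)-vinyllithium F7. This displaces mentholate from 5 with inversion at sulfur and retention of alkene geometry. The route is rejoined at 9, so the alkene geometry is fixed before the S–C bond is made, and both 7 and the hydride step are bypassed.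

**Step 6.** α-Elimination or self-condensation of the chlorinated enolate may outrun the SN2 alkylation at the temperature the alkylation needs.

The fallback sets out from 10. Oxidation with MnO2 in CH2Cl2 gives 4-benzyloxy-3-methoxybenzaldehyde F8. Enolate 13 adds to F8 at −78 °C in an aldol addition that is far faster than alkylation. A cold AcOH quench, which prevents Darzens closure, gives the β-hydroxy-α,α-dichloro ester F9. Ionic deoxygenation with Et3SiH and BF3·OEt2 through the p-alkoxybenzyl cation removes the hydroxyl group, and the route is rejoined at 14.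

**Further compounds**

F1 | step 9 | dichloroketene | O=C=C(Cl)Cl
F2 | step 9 | (4S,5S)-4-(3-benzyloxy-4-methoxybenzyl)-3,3-dichloro-5-(p-tolylsulfanyl)dihydrofuran-2(3H)-one | COc1ccc(C[C@H]2[C@H](Sc3ccc(C)cc3)OC(=O)C2(Cl)Cl)cc1OCc1ccccc1
F3 | step 9 | (R)-4-(3-benzyloxy-4-methoxybenzyl)dihydrofuran-2(3H)-one | COc1ccc(C[C@H]2COC(=O)C2)cc1OCc1ccccc1
F4 | step 9 | lithium enolate of (R)-4-(3-benzyloxy-4-methoxybenzyl)dihydrofuran-2(3H)-one | COc1ccc(C[C@H]2COC([O-])=C2)cc1OCc1ccccc1.[Li+]
F5 | step 3 | (E)-[3-(3-benzyloxy-4-methoxyphenyl)prop-1-enyl]zirconocene chloride (cyclopentadienyl rings drawn sigma-bound) | Cl[Zr](/C=C/Cc1ccc(OC)c(OCc2ccccc2)c1)(C1C=CC=C1)C1C=CC=C1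
F6 | step 3 | (E)-2-benzyloxy-4-(3-iodoprop-2-en-1-yl)-1-methoxybenzene | COc1ccc(C/C=C/I)cc1OCc1ccccc1
F7 | step 3 | (E)-[3-(3-benzyloxy-4-methoxyphenyl)prop-1-enyl]lithium | [Li]/C=C/Cc1ccc(OC)c(OCc2ccccc2)c1
F8 | step 6 | 4-benzyloxy-3-methoxybenzaldehyde | COc1cc(C=O)ccc1OCc1ccccc1
F9 | step 6 | methyl 3-(4-benzyloxy-3-methoxyphenyl)-2,2-dichloro-3-hydroxypropanoate (racemic) | COC(=O)C(Cl)(Cl)C(O)c1ccc(OCc2ccccc2)c(OC)c1
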